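The pitfall with a poorly soluble nucleophile is to put its solubility into the rate law: 8.3 mM held for 2.0 min reckons to 83.4% of the electrophile used, and I don't trust that figure.

electrophile 15 mM; buffer base 0.200 equiv; buffer acid 1.00 equiv; solid nucleophile 2.00 equiv; time 2.0 min

* part of the electrophile that has reacted at 2.0 min
* pH of the solution at 2.0 min

- acid is the free proton; pH is minus the decimal logarithm of its molar concentration
- given per volume of solution although it is solid: solid nucleophile
- at the start none of the solid nucleophile is in solution
- run time (flask): 2.0 min

    electrophile + nucleophile → acid + product + leaving group (k1 = 1.8 M⁻¹ s⁻¹)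
    protonated nucleophile ⇌ nucleophile + acid, settled at all times (K2 = 1.3 × 10⁻⁶ M)
    buffer acid ⇌ buffer base + acid, settled at all times (K3 = 1.0 × 10⁻⁸ M)
    solid nucleophile ⇌ nucleophile, rate k4*(cs4 - [nucleophile]) while solid is left; crystals form when [nucleophile] > cs4 (cs4 = 8.3 mM, k4 = 0.019 s⁻¹)
    nucleophile ⇌ dormant form (K5 = 30, k5 = 0.040 s⁻¹)

So I first ask how much nucleophile stands in solution. It enters by dissolving, with coefficient 0.019 s⁻¹, and leaves by turning dormant, 0.040 s⁻¹, and by attacking the electrophile, 0.0270 s⁻¹ as charged. I set aside the way back from the dormant form. The two losses together are faster than dissolving, so c(nucleophile) levels off well below the solubility, at 1.83 mM. This is the plateau level: dissolving coefficient times solubility, divided by the sum of the three constants. The inverse of that sum gives the lag, 11.6 s.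

Does the plateau last? Dissolving at that level would use up the solid charge in 4.07 min, longer than the run, so I take the plateau to hold for the run. The electrophile then decays pseudo-first-order, and integrating gives ln(c0/c) = k1 × plateau × (time − lag), which means 30.1% has reacted.

What does that do to the pH? The reaction frees 4.51 mM of acid, more than the 3.00 mM of buffer base. I let the excess protonate nucleophile, and setting that excess against the plateau gives pH 5.97.

The forecast says 29% and 5.9, each a little below mine, holding dissolution “opposed by fast loss to the dormant form and by reaction”.

The simulation gives 29.9% and pH 5.92.

In this flask c(nucleophile) reads 1.86 mM after 1.00 min and 1.75 mM after 2.00 min, beside the plateau of 1.83 mM. After 2.00 min the forward step to the dormant form uses nucleophile 2.1 times as fast as the step to product. For the neighbouring flask read at 50 s, the same plateau and lag give 11.9%, and that flask reads 11.9%.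

(Its constants belong to no real substance; the rest is arithmetic.)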